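Everything rests on cutting ring A free at both of its carbon substituents: the C9a–C9 bond to the carbinol carbon and the C4a–C5 bond to the later spiro carbon (benzo[7]annulene numbering of the target). Because C4a lies beside the C4 methoxy group and C9a beside the only aromatic hydrogen (C1–H), 3,4,5-trimethoxybenzyne takes up a lithiated dithiane at the carbon remote from oxygen and leaves the aryl anion beside methoxy, where zinc and palladium attach ring B. One flask thus joins a stereodefined 2-alkyl-1,3-dithiane (both methyl centres from (2S,3S)-2,3-dimethylsuccinic acid), 5-bromo-1,2,3-trimethoxybenzene and a silyl-protected 4-bromo-2,6-dimethoxyphenol; fluoride-triggered phenoxide para-alkylation later closes the seven-membered spiro ring.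

Key step: step 6

Remark: atom labels follow the spiro[benzo[7]annulene-5,1′-cyclohexadiene] numbering of the target (C5 spiro carbon = C1′ of ring B, C6 CH2, C7 and C8 CHMe, C9 carbinol). Ring A is the trimethoxybenzene ring, ring B the dienone ring or its phenol precursor. Ar = 3,4,5-trimethoxy-2-[3,5-dimethoxy-4-(triisopropylsilyloxy)phenyl]phenyl. Compounds 1, 5, 7 and 9 are taken as purchasable.

Step 1
Reactants: 1 (2S,3S)-2,3-dimethylsuccinic acid
Product: 2 (2S,3S)-2,3-dimethylbutane-1,4-diol
Conditions: LiAlH4, THF, 0 °C to reflux; H2O/NaOH work-up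
Reagents that add atoms: none
Why: Hydride reduction of both carboxyl groups (LiAlH4 reduction of a carboxylic acid) should proceed without loss of configuration, because the aluminium carboxylates formed first do not enolise.

Step 2
Reactants: 2 (2S,3S)-2,3-dimethylbutane-1,4-diol
Product: 3 (2S,3S)-4-(tert-butyldimethylsilyloxy)-2,3-dimethylbutan-1-ol
Conditions: NaH (1.0 equiv), THF, 0 °C to rt; TBSCl (1.0 equiv)
Reagents that add atoms: tert-butyldimethylsilyl chloride (TBSCl), CC(C)(C)[Si](C)(C)Cl
Why: O-Silylation of the sparingly soluble monosodium alkoxide favours the mono-ether, and since the two hydroxyl groups are homotopic (C2 axis) only one mono-ether can form.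

Step 3
Reactants: 3 (2S,3S)-4-(tert-butyldimethylsilyloxy)-2,3-dimethylbutan-1-ol
Product: 4 (2S,3S)-4-(tert-butyldimethylsilyloxy)-2,3-dimethylbutanal
Conditions: 2,2,6,6-tetramethylpiperidin-1-oxyl (TEMPO, cat.), PhI(OAc)2, CH2Cl2, rt
Reagents that add atoms: none
Why: Oxoammonium-mediated oxidation of a primary alcohol stops at the aldehyde and needs no amine base, so the α-stereocentre should not epimerise and the silyl ether is untouched.

Step 4
Reactants: 4 (2S,3S)-4-(tert-butyldimethylsilyloxy)-2,3-dimethylbutanal; 5 propane-1,3-dithiol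
Product: 6 2-[(2S,3S)-4-(tert-butyldimethylsilyloxy)-3-methylbutan-2-yl]-1,3-dithiane
Conditions: MgBr2·OEt2, Et2O, 0 °C to rt
Reagents that add atoms: none
Why: Lewis-acid-promoted dithioacetalisation with the mild MgBr2·OEt2 should leave the primary silyl ether in place and avoid enolisation of the α-branched aldehyde.

Step 5
Reactants: 7 4-bromo-2,6-dimethoxyphenol
Product: 8 (4-bromo-2,6-dimethoxyphenoxy)triisopropylsilane
Conditions: NaH, THF/DMF, 0 °C; TIPSCl, rt
Reagents that add atoms: triisopropylsilyl chloride (TIPSCl), CC(C)[Si](Cl)(C(C)C)C(C)C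
Why: O-Silylation of the sodium phenoxide gives an aryl silyl ether that withstands organozinc/palladium chemistry, borane and buffered HF, yet is cleaved by fluoride under basic conditions faster than any alkyl silyl ether, so that step 12 needs no hydrogenolysis next to the electron-rich benzylic C–O bond.

Step 6
Reactants: 6 2-[(2S,3S)-4-(tert-butyldimethylsilyloxy)-3-methylbutan-2-yl]-1,3-dithiane; 9 5-bromo-1,2,3-trimethoxybenzene; 8 (4-bromo-2,6-dimethoxyphenoxy)triisopropylsilane
Product: 14 2-[(2S,3S)-4-(tert-butyldimethylsilyloxy)-3-methylbutan-2-yl]-2-Ar-1,3-dithiane, via 2-lithio dithiane 10 (not isolated), via 3,4,5-trimethoxybenzyne 11 (not isolated), via aryllithium adduct 12 (not isolated), via arylzinc chloride 13 (not isolated)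
Conditions: n-BuLi, THF, −30 °C; 9, then LiTMP (lithium 2,2,6,6-tetramethylpiperidide), −78 to −30 °C; ZnCl2, THF, −30 °C to rt; 8, Pd(OAc)2 (5 mol %), 2-dicyclohexylphosphino-2′,6′-dimethoxybiphenyl (SPhos, 10 mol %), 60 °C
Reagents that add atoms: none
Why: LiTMP removes the proton of 9 between bromine and methoxy, LiBr is lost, and the aryne 11 is attacked by the dithianyl carbanion 10 at the aryne carbon remote from the flanking methoxy group, so that the aryllithium 12 sits ortho to that inductively withdrawing, lithium-coordinating oxygen. Transmetalation with ZnCl2 gives arylzinc 13, which zerovalent palladium (formed from Pd(OAc)2 and SPhos) couples with bromide 8 by oxidative addition, transmetalation and reductive elimination (Negishi coupling). The closest known reaction type is the addition of lithiated carbon nucleophiles to 3-alkoxyarynes with trapping of the 2-metallated arene by electrophiles or by cross-coupling (aryne 1,2-difunctionalisation). No ring closes and no stereocentre forms; the two methyl-bearing centres of 6 carry no acidic hydrogen under these conditions and pass through unchanged. The step needs regioselective addition to the unsymmetrical aryne, which methoxy on one side of the triple bond against hydrogen on the other secures, and it needs the dithianyl anion to outcompete the amide base, which the bulk of LiTMP secures. The bulky dialkylbiarylphosphine is chosen because the arylzinc carbon is flanked by methoxy and by the quaternary dithiane carbon.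

Step 7
Reactants: 14 2-[(2S,3S)-4-(tert-butyldimethylsilyloxy)-3-methylbutan-2-yl]-2-Ar-1,3-dithiane
Product: 15 (2S,3S)-1-Ar-4-(tert-butyldimethylsilyloxy)-2,3-dimethylbutan-1-one
Conditions: MeI, CaCO3, MeCN/H2O (9:1), 45 °C
Reagents that add atoms: water, O
Why: Alkylative dethioacetalisation (S-methylation, ring opening to a thionium ion stabilised by the para-methoxy group of ring A, hydrolysis) is non-oxidising and carbonate-buffered, so the electron-rich rings, both silyl ethers and the α-stereocentre should survive.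

Step 8
Reactants: 15 (2S,3S)-1-Ar-4-(tert-butyldimethylsilyloxy)-2,3-dimethylbutan-1-one
Product: 16 (1R,2S,3S)-1-Ar-4-(tert-butyldimethylsilyloxy)-2,3-dimethylbutan-1-ol
Conditions: 1-methyl-3,3-diphenyltetrahydro-1H,3H-pyrrolo[1,2-c][1,3,2]oxazaborole (Me-CBS, 1.0 equiv, enantiomer chosen for the 1R configuration of 16), BH3·SMe2, THF, −20 °C; MeOH
Reagents that add atoms: none
Why: In this Corey–Bakshi–Shibata reduction the ketone should bind the catalyst boron with the bulky biaryl group turned away, so that hydride from the nitrogen-bound borane sets C1 in the sense fixed by the catalyst enantiomer, here to give 1R; catalyst control is required because the Felkin–Anh bias of the α-methyl ketone points to the 1S epimer.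

Step 9
Reactants: 16 (1R,2S,3S)-1-Ar-4-(tert-butyldimethylsilyloxy)-2,3-dimethylbutan-1-ol
Product: 17 (1R,2S,3S)-1-Ar-1,4-bis(tert-butyldimethylsilyloxy)-2,3-dimethylbutane
Conditions: TBSOTf, 2,6-lutidine, CH2Cl2, 0 °C
Reagents that add atoms: tert-butyldimethylsilyl trifluoromethanesulfonate (TBSOTf), CC(C)(C)[Si](C)(C)OS(=O)(=O)C(F)(F)F
Why: O-Silylation with the silyl triflate reaches the hindered secondary alcohol while lutidine prevents ionisation of the benzylic C–O bond, and the ether keeps the carbinol oxygen from closing a tetrahydrofuran onto the primary carbon later.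

Step 10
Reactants: 17 (1R,2S,3S)-1-Ar-1,4-bis(tert-butyldimethylsilyloxy)-2,3-dimethylbutane
Product: 18 (2S,3S,4R)-4-Ar-4-(tert-butyldimethylsilyloxy)-2,3-dimethylbutan-1-ol
Conditions: HF·pyridine, pyridine, THF, 0 °C
Reagents that add atoms: none
Why: Buffered HF·pyridine desilylation should remove the unhindered primary silyl ether far faster than the hindered secondary benzylic one or the aryl silyl ether, which resists acidic fluoride.

Step 11
Reactants: 18 (2S,3S,4R)-4-Ar-4-(tert-butyldimethylsilyloxy)-2,3-dimethylbutan-1-ol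
Product: 19 (2S,3S,4R)-4-Ar-4-(tert-butyldimethylsilyloxy)-2,3-dimethylbutyl methanesulfonate
Conditions: MsCl, Et3N, CH2Cl2, 0 °C
Reagents that add atoms: methanesulfonyl chloride (MsCl), CS(=O)(=O)Cl
Why: Mesylation of the primary alcohol is unambiguous because 18 carries no other free OH or NH group.

Step 12
Reactants: 19 (2S,3S,4R)-4-Ar-4-(tert-butyldimethylsilyloxy)-2,3-dimethylbutyl methanesulfonate
Product: 21 (7R,8S,9R)-9-(tert-butyldimethylsilyloxy)-2,3,3′,4,5′-pentamethoxy-7,8-dimethyl-6,7,8,9-tetrahydrospiro[benzo[7]annulene-5,1′-cyclohexa[2,5]diene]-4′-one, via cesium phenoxide 20 (not isolated)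
Conditions: CsF, DMF (0.005 M), 60–80 °C
Reagents that add atoms: none
Why: Fluoride should cleave only the aryl O–Si bond, and the cesium phenoxide 20 then displaces the mesylate through its para carbon C1′ in an intramolecular SN2 reaction (7-exo-tet phenoxide para-C-alkylation, an alkylative dearomatisation); intramolecular O-alkylation is geometrically impossible, the ortho carbons carry methoxy groups, high dilution suppresses intermolecular O-alkylation, and C5 is no stereocentre because ring B is symmetric.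

Step 13
Reactants: 21 (7R,8S,9R)-9-(tert-butyldimethylsilyloxy)-2,3,3′,4,5′-pentamethoxy-7,8-dimethyl-6,7,8,9-tetrahydrospiro[benzo[7]annulene-5,1′-cyclohexa[2,5]diene]-4′-one
Product: 22 (7R,8S,9R)-9-hydroxy-2,3,3′,4,5′-pentamethoxy-7,8-dimethyl-6,7,8,9-tetrahydrospiro[benzo[7]annulene-5,1′-cyclohexa[2,5]diene]-4′-one (CNP0288561.1)
Conditions: HF·pyridine (excess), THF, rt
Reagents that add atoms: none
Why: Fluoride-mediated desilylation under these mildly acidic conditions should free the C9 hydroxyl without a dienone–phenol rearrangement or ionisation of the benzylic alcohol, giving the target with C7 and C8 from 1 and C9 from step 8.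

Compound list
1 | (2S,3S)-2,3-dimethylsuccinic acid | OC(=O)[C@@H](C)[C@H](C)C(=O)O | starting material
2 | (2S,3S)-2,3-dimethylbutane-1,4-diol | OC[C@@H](C)[C@H](C)CO | intermediate
3 | (2S,3S)-4-(tert-butyldimethylsilyloxy)-2,3-dimethylbutan-1-ol | CC(C)(C)[Si](C)(C)OC[C@@H](C)[C@H](C)CO | intermediate
4 | (2S,3S)-4-(tert-butyldimethylsilyloxy)-2,3-dimethylbutanal | CC(C)(C)[Si](C)(C)OC[C@@H](C)[C@H](C)C=O | intermediate
5 | propane-1,3-dithiol | SCCCS | starting material
6 | 2-[(2S,3S)-4-(tert-butyldimethylsilyloxy)-3-methylbutan-2-yl]-1,3-dithiane | CC(C)(C)[Si](C)(C)OC[C@@H](C)[C@H](C)C1SCCCS1 | intermediate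
7 | 4-bromo-2,6-dimethoxyphenol | COc1cc(Br)cc(OC)c1O | starting material
8 | (4-bromo-2,6-dimethoxyphenoxy)triisopropylsilane | COc1cc(Br)cc(OC)c1O[Si](C(C)C)(C(C)C)C(C)C | intermediate
9 | 5-bromo-1,2,3-trimethoxybenzene | COc1cc(Br)cc(OC)c1OC | starting material
10 | 2-lithio derivative of dithiane 6 (formed in the flask in step 6) | CC(C)(C)[Si](C)(C)OC[C@@H](C)[C@H](C)C1([Li])SCCCS1 | intermediate
11 | 3,4,5-trimethoxybenzyne (formed in the flask in step 6) | COC1=C(OC)C(OC)=CC#C1 | intermediate
12 | aryllithium adduct: dithiane 6 joined through C2 to C1 of a 2-lithio-3,4,5-trimethoxyphenyl ring (formed in the flask in step 6) | CC(C)(C)[Si](C)(C)OC[C@@H](C)[C@H](C)C1(SCCCS1)c1cc(OC)c(OC)c(OC)c1[Li] | intermediate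
13 | arylzinc chloride corresponding to 12 (formed in the flask in step 6) | CC(C)(C)[Si](C)(C)OC[C@@H](C)[C@H](C)C1(SCCCS1)c1cc(OC)c(OC)c(OC)c1[Zn]Cl | intermediate
14 | 2-[(2S,3S)-4-(tert-butyldimethylsilyloxy)-3-methylbutan-2-yl]-2-Ar-1,3-dithiane | CC(C)(C)[Si](C)(C)OC[C@@H](C)[C@H](C)C1(SCCCS1)c1cc(OC)c(OC)c(OC)c1-c1cc(OC)c(O[Si](C(C)C)(C(C)C)C(C)C)c(OC)c1 | intermediate
15 | (2S,3S)-1-Ar-4-(tert-butyldimethylsilyloxy)-2,3-dimethylbutan-1-one | CC(C)(C)[Si](C)(C)OC[C@@H](C)[C@H](C)C(=O)c1cc(OC)c(OC)c(OC)c1-c1cc(OC)c(O[Si](C(C)C)(C(C)C)C(C)C)c(OC)c1 | intermediate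
16 | (1R,2S,3S)-1-Ar-4-(tert-butyldimethylsilyloxy)-2,3-dimethylbutan-1-ol | CC(C)(C)[Si](C)(C)OC[C@@H](C)[C@H](C)[C@@H](O)c1cc(OC)c(OC)c(OC)c1-c1cc(OC)c(O[Si](C(C)C)(C(C)C)C(C)C)c(OC)c1 | intermediate
17 | (1R,2S,3S)-1-Ar-1,4-bis(tert-butyldimethylsilyloxy)-2,3-dimethylbutane | CC(C)(C)[Si](C)(C)OC[C@@H](C)[C@H](C)[C@@H](O[Si](C)(C)C(C)(C)C)c1cc(OC)c(OC)c(OC)c1-c1cc(OC)c(O[Si](C(C)C)(C(C)C)C(C)C)c(OC)c1 | intermediate
18 | (2S,3S,4R)-4-Ar-4-(tert-butyldimethylsilyloxy)-2,3-dimethylbutan-1-ol | OC[C@@H](C)[C@H](C)[C@@H](O[Si](C)(C)C(C)(C)C)c1cc(OC)c(OC)c(OC)c1-c1cc(OC)c(O[Si](C(C)C)(C(C)C)C(C)C)c(OC)c1 | intermediate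
19 | (2S,3S,4R)-4-Ar-4-(tert-butyldimethylsilyloxy)-2,3-dimethylbutyl methanesulfonate | CS(=O)(=O)OC[C@@H](C)[C@H](C)[C@@H](O[Si](C)(C)C(C)(C)C)c1cc(OC)c(OC)c(OC)c1-c1cc(OC)c(O[Si](C(C)C)(C(C)C)C(C)C)c(OC)c1 | intermediate
20 | cesium phenoxide of 19 after loss of the triisopropylsilyl group (formed in the flask in step 12) | CS(=O)(=O)OC[C@@H](C)[C@H](C)[C@@H](O[Si](C)(C)C(C)(C)C)c1cc(OC)c(OC)c(OC)c1-c1cc(OC)c([O-])c(OC)c1.[Cs+] | intermediate
21 | (7R,8S,9R)-9-(tert-butyldimethylsilyloxy)-2,3,3′,4,5′-pentamethoxy-7,8-dimethyl-6,7,8,9-tetrahydrospiro[benzo[7]annulene-5,1′-cyclohexa[2,5]diene]-4′-one | COC1=CC2(C=C(OC)C1=O)C[C@@H](C)[C@H](C)[C@@H](O[Si](C)(C)C(C)(C)C)c1cc(OC)c(OC)c(OC)c12 | intermediate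
22 | (7R,8S,9R)-9-hydroxy-2,3,3′,4,5′-pentamethoxy-7,8-dimethyl-6,7,8,9-tetrahydrospiro[benzo[7]annulene-5,1′-cyclohexa[2,5]diene]-4′-one (CNP0288561.1) | COC1=CC2(C=C(OC)C1=O)C[C@@H](C)[C@H](C)[C@@H](O)c1cc(OC)c(OC)c(OC)c12 | target

Total step count: 13. Longest linear sequence: 12 steps (1 → 2 → 3 → 4 → 6 → 14 → 15 → 16 → 17 → 18 → 19 → 21 → 22; step 5 is a one-step branch).

Steps most likely to fail

Step 6. The aryne may be consumed unselectively (self-condensation, addition of the amide base, the dithianyl anion acting only as a base), or the congested arylzinc may fail to transmetalate to palladium. The fallback avoids aryne and dithiane altogether; it sets out from aldehyde 4, bromide 9 and bromide 8 and comes back at ketone 15. Bromine–lithium exchange on 9 (n-BuLi, THF, −78 °C) and addition of the aryllithium to 4 should give (2S,3S)-4-(tert-butyldimethylsilyloxy)-2,3-dimethyl-1-(3,4,5-trimethoxyphenyl)butan-1-ol F1 as a mixture of C1 epimers. Dess–Martin periodinane would oxidise it to (2S,3S)-4-(tert-butyldimethylsilyloxy)-2,3-dimethyl-1-(3,4,5-trimethoxyphenyl)butan-1-one F2. NBS in MeCN should brominate ring A ortho to the acyl group, the usual site in 3,4,5-trimethoxyphenyl carbonyl compounds, to give (2S,3S)-1-(2-bromo-3,4,5-trimethoxyphenyl)-4-(tert-butyldimethylsilyloxy)-2,3-dimethylbutan-1-one F3. Bromide 8 is converted by bromine–lithium exchange and 2-isopropoxy-4,4,5,5-tetramethyl-1,3,2-dioxaborolane into 2-[3,5-dimethoxy-4-(triisopropylsilyloxy)phenyl]-4,4,5,5-tetramethyl-1,3,2-dioxaborolane F4. Suzuki–Miyaura coupling of F3 with F4 (Pd(OAc)2, SPhos, K3PO4, toluene/H2O) would give 15, so step 7 is no longer needed.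

Step 8. Facial selectivity may be poor, because the catalyst has to override the Felkin–Anh bias of the α-methyl ketone and must tell the biaryl group from a branched alkyl group. The fallback uses the substrate bias instead of fighting it; it sets out from ketone 15 and comes back at carbinol 16. Reduction with LiBH(s-Bu)3 (THF, −78 °C) should give the Felkin–Anh product (1S,2S,3S)-1-Ar-4-(tert-butyldimethylsilyloxy)-2,3-dimethylbutan-1-ol F5. Mitsunobu inversion (4-nitrobenzoic acid, PPh3, diisopropyl azodicarboxylate, toluene) would convert it into (1R,2S,3S)-1-Ar-4-(tert-butyldimethylsilyloxy)-2,3-dimethylbutyl 4-nitrobenzoate F6. Reductive ester cleavage with i-Bu2AlH (CH2Cl2, −78 °C), which spares the aryl silyl ether, returns 16.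

Step 12. Closure of the seven-membered ring may be too slow, so that intermolecular O-alkylation, base-induced elimination of the mesylate, or fluoride attack on the carbinol silyl ether followed by tetrahydrofuran formation take over. The fallback replaces sulfonate displacement under fluoride by a dehydrative Mitsunobu-type spirocyclisation that needs neither fluoride nor external base in the ring-closing flask; it sets out from alcohol 18 and comes back at 21. One equivalent of Bu4NF (THF, −20 °C) should remove only the aryl silyl group and give (2S,3S,4R)-4-(tert-butyldimethylsilyloxy)-4-[2-(4-hydroxy-3,5-dimethoxyphenyl)-3,4,5-trimethoxyphenyl]-2,3-dimethylbutan-1-ol F7. Activation of its primary alcohol with PBu3 and 1,1′-(azodicarbonyl)dipiperidine in toluene at high dilution generates a phenoxide/alkoxyphosphonium ion pair within one molecule, and its collapse through the para carbon would give 21. This is the reaction type known for spirocyclisations of hydroxyalkyl phenols to spirocyclohexadienones; the silyl ether on C9 stays untouched.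

Further compounds
F1 | step 6 | (2S,3S)-4-(tert-butyldimethylsilyloxy)-2,3-dimethyl-1-(3,4,5-trimethoxyphenyl)butan-1-ol (both C1 epimers) | CC(C)(C)[Si](C)(C)OC[C@@H](C)[C@H](C)C(O)c1cc(OC)c(OC)c(OC)c1
F2 | step 6 | (2S,3S)-4-(tert-butyldimethylsilyloxy)-2,3-dimethyl-1-(3,4,5-trimethoxyphenyl)butan-1-one | CC(C)(C)[Si](C)(C)OC[C@@H](C)[C@H](C)C(=O)c1cc(OC)c(OC)c(OC)c1
F3 | step 6 | (2S,3S)-1-(2-bromo-3,4,5-trimethoxyphenyl)-4-(tert-butyldimethylsilyloxy)-2,3-dimethylbutan-1-one | CC(C)(C)[Si](C)(C)OC[C@@H](C)[C@H](C)C(=O)c1cc(OC)c(OC)c(OC)c1Br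
F4 | step 6 | 2-[3,5-dimethoxy-4-(triisopropylsilyloxy)phenyl]-4,4,5,5-tetramethyl-1,3,2-dioxaborolane | COc1cc(cc(OC)c1O[Si](C(C)C)(C(C)C)C(C)C)B1OC(C)(C)C(C)(C)O1
F5 | step 8 | (1S,2S,3S)-1-Ar-4-(tert-butyldimethylsilyloxy)-2,3-dimethylbutan-1-ol | CC(C)(C)[Si](C)(C)OC[C@@H](C)[C@H](C)[C@H](O)c1cc(OC)c(OC)c(OC)c1-c1cc(OC)c(O[Si](C(C)C)(C(C)C)C(C)C)c(OC)c1
F6 | step 8 | (1R,2S,3S)-1-Ar-4-(tert-butyldimethylsilyloxy)-2,3-dimethylbutyl 4-nitrobenzoate | CC(C)(C)[Si](C)(C)OC[C@@H](C)[C@H](C)[C@@H](OC(=O)c1ccc(cc1)[N+](=O)[O-])c1cc(OC)c(OC)c(OC)c1-c1cc(OC)c(O[Si](C(C)C)(C(C)C)C(C)C)c(OC)c1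
F7 | step 12 | (2S,3S,4R)-4-(tert-butyldimethylsilyloxy)-4-[2-(4-hydroxy-3,5-dimethoxyphenyl)-3,4,5-trimethoxyphenyl]-2,3-dimethylbutan-1-ol | OC[C@@H](C)[C@H](C)[C@@H](O[Si](C)(C)C(C)(C)C)c1cc(OC)c(OC)c(OC)c1-c1cc(OC)c(O)c(OC)c1
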